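The vessel is stirred at constant volume, and reagent serves two steps: with substrate it gives open intermediate, with partner it gives second intermediate, and target needs one of each.

| setting | Sunday's | Saturday's | Wednesday's | Monday's | autumn | summer | noon | midnight |
|---|---|---|---|---|---|---|---|---|
| substrate | 0.050 M | 0.050 M | 0.050 M | 0.10 M | 0.050 M (fed, over 25 h) | 0.050 M | 0.050 M | 0.050 M |
| partner | 1.1 equiv | 0.55 equiv | 2.2 equiv | 1.1 equiv | 1.10 equiv | 1.10 equiv (fed, over 25 h) | 1.10 equiv (fed, over 2.5 h) | 1.10 equiv |
| reagent | 1.1 equiv | 1.1 equiv | 1.1 equiv | 1.1 equiv | 1.10 equiv | 1.10 equiv | 1.10 equiv | 1.10 equiv |
| capture agent | 5 mM | 5 mM | 5 mM | 5 mM | 5.00 mM | 5.00 mM | 5.00 mM | 5.00 mM |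
| remark | run made earlier | run made earlier | run made earlier | run made earlier | all else is in the flask from the start; the feed brings no volume worth counting | all else is in the flask from the start; the feed brings no volume worth counting | all else is in the flask from the start; the feed brings no volume worth counting | everything together at the start |
| time |  |  |  |  | 30 h | 30 h | 30 h | 30 h |

- Sunday's (time / h: target / %): 2.50: 1.3; 6.00: 4.2; 12.0: 5.8; 20.0: 6.8
- Saturday's (time / h: target / %): 4.00: 2.1; 10.0: 2.9; 20.0: 2.8; 30.0: 4.1
- Wednesday's (time / h: target / %): 2.50: 3.5; 6.00: 7.2; 12.0: 9.3; 30.0: 11.7
- Monday's (time / h: target / %): 2.50: 2.6; 6.00: 5.5; 12.0: 6.4; 30.0: 8.1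

(readings scatter by 0.5 percentage points)

- the flask with the highest amount of target, in percent of the substrate charged ("all alike" if they lie within 1.5 percentage points) (autumn / summer / noon / midnight / all alike)
- final target, as a percentage of the substrate charged, in autumn
- final target, as a percentage of the substrate charged, in summer
- final target, as a percentage of the substrate charged, in noon
- final target, as a percentage of the substrate charged, in midnight

- percentages count the substrate that a species holds: one homo product counts as two
- candidate steps: substrate + reagent -> open intermediate; reagent + partner -> second intermediate; open intermediate + second intermediate -> target; 2 open intermediate -> homo product; target <-> isomer of the product; open intermediate + capture agent -> trapped intermediate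

The rungs can be read from the runs. The rung to measure against is the rise of target: Sunday's run reads 4.2% at 6.00 h, against 6.8% at 20.0 h, so 6.00 h serves as the rise time. Noon's feed of 2.5 h is shorter than that, so noon should look like midnight. The slow feed of 25 h is longer, by a stretch (feed time over rise time) of 4.17. After the rise comes a late creep, as in Wednesday's run, which reads 9.3% at 12.0 h and 11.7% at 30.0 h.

The target read at 30.0 h rises with the partner charge, though Monday's run also differs in substrate, at 0.10 M. Call the take the target formed per equivalent of partner when everything starts together: Monday's run gives 7.36% of the substrate charged per equivalent, Saturday's 7.45%, Wednesday's 5.32%. At one moment, the share of reagent going to partner rises with the ratio of partner to substrate. Monday's take on 1.10 equiv of partner gives a base of 8.10% as my estimate for midnight, and about that for noon. My own reckoning multiplies the base by the stretch for autumn, where fed substrate stands dilute, giving 33.8%. It divides by the stretch for summer, where partner arrives late, giving 1.94%.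

The forecast also names autumn, but at 13%, less than my figure, with summer 2%, noon 6.5% and midnight 7.4%: “I expect it to be best, but this is quite uncertain”.

The flasks give autumn as the best: autumn 20.1%, summer 2.88%, noon 6.05%, midnight 7.12%.

    substrate + reagent → open intermediate (k = 14.5 M⁻¹ h⁻¹)
    reagent + partner → second intermediate (k = 0.348 M⁻¹ h⁻¹)
    open intermediate + second intermediate → target (k = 26.0 M⁻¹ h⁻¹)
    2 open intermediate → homo product (k = 2.07 M⁻¹ h⁻¹)
    target ⇌ isomer of the product (K = 0.175, k = 0.0720 h⁻¹)
    open intermediate + capture agent → trapped intermediate (k = 0.0619 M⁻¹ h⁻¹)

At midnight's start, reagent goes to partner at 0.0264 of its rate to substrate; in autumn substrate enters by feed, and the step of reagent with partner has 24% of its turnover up to 30 h behind it after 3.00 h. By 30 h, partner spent amounts to 23.9% of the substrate charged in autumn, with target plus isomer of the product at 23.5%; in midnight the two figures are 8.73% and 8.33%. Autumn's target is 2.48 times the base, less than the stretch.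

With that factor, the take gives 12.0% for the neighbour of autumn charged with 0.660 equiv of partner; that flask gives 13.1%.

The data were computed for substances that don't exist; the scatter is artificial.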